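**Retrosynthetic overview**
1. GA87 ⇒ (global desilylation) 3-O-TBS/7-SEM-protected GA87 ⇒ (C13–C16 disconnection, key step) a ring-D-seco alkynyl 12α-hydroxy-13-ketone; a SmI2 ketyl–alkyne 5-exo-dig closure rebuilds ring D, the 13-OH and the 16-methylene in one operation.
2. C12–O ⇒ axial α-bromination of the ring C ketone, then SN2 inversion with formate; this ketone, the only handle that makes C12 addressable, exists only once ring D has been excised.
3. Alkyne ⇒ aldehyde (Ohira–Bestmann returns C17) ⇒ 13,16-diol cleavage ⇒ ozonolysis of the C16=C17 methylene of protected gibberellic acid.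
4. Ring order: rings A, B and C (with C3, C4, C5, C6, C8, C9, C10) arrive intact in gibberellic acid; ring D is opened, ring C is oxidised at C12, and ring D is the only ring formed (last).

Assumption: gibberellic acid (GA3), a bulk fermentation product sold enantiopure, is accepted as the commercial starting material; the obvious plan (direct C12 functionalisation of the intact tetracycle) is deliberately replaced by a ring D excision / re-annulation.

Conventions: gibberellin numbering; GA87 is the target gibberellin, (12S)-12α-hydroxy-GA3. On ring C, β = the face carrying the C15–C16 bridge (the C8 side chain in seco compounds), α = the opposite face. TBS = tert-butyldimethylsilyl, SEM = 2-(trimethylsilyl)ethoxymethyl.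

**Route**

Step 1
Reactants: 1 gibberellic acid (GA3)
Product: 2 GA3 7-SEM ester
Conditions: SEMCl (1.1 equiv), i-Pr2NEt, THF/DMF, 0 °C → rt
Reagents that add atoms: 2-(trimethylsilyl)ethoxymethyl chloride (SEMCl), C[Si](C)(C)CCOCCl
Why: Esterification by carboxylate O-alkylation; the ammonium carboxylate is far more nucleophilic toward the chloromethyl ether than the hindered 3-OH or the tertiary 13-OH, and no stereocentre is touched.

Step 2
Reactants: 2 GA3 7-SEM ester
Product: 3 3-O-TBS-GA3 7-SEM ester
Conditions: TBSCl, imidazole, DMF, rt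
Reagents that add atoms: tert-butyldimethylsilyl chloride (TBSCl), CC(C)(C)[Si](C)(C)Cl
Why: Silyl ether formation is selective for the secondary allylic 3-OH over the bridgehead tertiary 13-OH, and the ether blocks base-induced retro-aldol opening at C3–C4 in later steps.

Step 3
Reactants: 3 3-O-TBS-GA3 7-SEM ester
Product: 5 3-O-TBS-17-nor-16-hydroxy-GA3 7-SEM ester (13,16-diol), via 16-norketone 4 (not isolated)
Conditions: O3, CH2Cl2/MeOH, pyridine (cat.), Sudan Red 7B, −78 °C; then NaBH4, −78 → 0 °C
Reagents that add atoms: ozone, [O-][O+]=O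
Why: Ozonolysis with borohydride work-up: the electron-rich 1,1-disubstituted C16=C17 bond reacts much faster than the C1=C2 bond (deactivated by two flanking C–O bonds), and NaBH4 then reduces the ketol carbonyl in the pot before any acyloin shift; the C16 configuration is irrelevant because that centre becomes an aldehyde in step 4.

Step 4
Reactants: 5 3-O-TBS-17-nor-16-hydroxy-GA3 7-SEM ester (13,16-diol)
Product: 6 seco keto-aldehyde
Conditions: Pb(OAc)4, CH2Cl2, 0 °C
Reagents that add atoms: none
Why: Criegee glycol cleavage of the C13–C16 bond (Pb(OAc)4 cleaves cis and rigid trans diols alike) excises ring D and unmasks C13 as a ring C cyclohexanone with C8 carrying CH2CHO; no stereocentre other than the vanishing C13 and C16 is affected.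

Step 5
Reactants: 6 seco keto-aldehyde
Product: 7 seco alkynyl ketone
Conditions: dimethyl (1-diazo-2-oxopropyl)phosphonate, K2CO3, MeOH, 0 °C → rt
Reagents that add atoms: dimethyl (1-diazo-2-oxopropyl)phosphonate (Ohira–Bestmann reagent), CC(=O)C(=[N+]=[N-])P(=O)(OC)OC
Why: Seyferth–Gilbert homologation in the Ohira–Bestmann variant converts the aldehyde (not the ketone) into the terminal alkyne and returns C17; the carbonate base is tolerated by the TBS-protected ring A and the very hindered C7 ester, and fast addition of the phosphonate anion to the aldehyde should outrun intramolecular aldolisation of the 1,5-keto aldehyde.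

Step 6
Reactants: 7 seco alkynyl ketone
Product: 9 12β-bromo ketone, via TMS enol ether 8 (not isolated)
Conditions: TMSOTf, Et3N, CH2Cl2, 0 °C; then NBS, THF, −78 °C
Reagents that add atoms: N-bromosuccinimide (NBS), O=C1CCC(=O)N1Br; trimethylsilyl triflate (TMSOTf), C[Si](C)(C)OS(=O)(=O)C(F)(F)F (its silyl group stays only in intermediate 8)
Why: Soft enolisation gives the C12=C13 silyl enol ether (the C14 side is neopentylic, next to quaternary C8), and electrophilic α-bromination of the silyl enol ether occurs by axial attack on the convex β face (opposite cis-fused ring B, in the ring C chair with C6 axial), setting (12R)-Br.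

Step 7
Reactants: 9 12β-bromo ketone
Product: 11 12α-hydroxy ketone, via 12α-formate 10 (not isolated)
Conditions: HCO2K, 18-crown-6 (cat.), DMF, rt; then MeOH, KHCO3 (cat.), 0 °C
Reagents that add atoms: HCO2K (potassium formate), [K+].[O-]C=O
Why: SN2 displacement of the axial α-bromo ketone by carboxylate inverts C12 to the equatorial, thermodynamically preferred 12α-oxygen, (12S), and the formate is then removed by mild transesterification.

Step 8
Reactants: 11 12α-hydroxy ketone
Product: 12 3-O-TBS-GA87 7-SEM ester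
Conditions: SmI2 (4 equiv), HMPA, t-BuOH, THF, −20 → 0 °C
Reagents that add atoms: none
Why: SmI2-mediated ketyl–alkyne reductive cyclisation (Stork-type, 5-exo-dig): the C13 ketyl adds to the internal alkyne carbon, and because the propargyl tether sits on the β face of C8 the new C13–C16 bond can only form on the β face, which restores the natural 13-OH configuration and the exocyclic 16-methylene; the 12-oxygen, held as a samarium alkoxide (a poor leaving group, as in the known cyclisations of α-oxygenated ketyls), is retained and the C12 centre is untouched.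

Step 9
Reactants: 12 3-O-TBS-GA87 7-SEM ester
Product: 13 GA87 (12α-hydroxy-GA3)
Conditions: 48% aq. HF, MeCN, 0 °C → rt
Reagents that add atoms: none
Why: Fluoride-induced desilylation cleaves the TBS ether and fragments the SEM ester (β-elimination releasing ethylene and formaldehyde) under mildly acidic, non-basic conditions that the allylic lactone, the 3-hydroxy-1-ene unit and the tertiary allylic 12,13-diol tolerate; no stereocentre is affected.

**Compound list**
1 | gibberellic acid (GA3): 3β,13-dihydroxy, C1=C2, 16-methylene, 19,10-lactone, 7-CO2H | C=C1C[C@]23C[C@@]1(O)CC[C@H]2[C@@]12C=C[C@H](O)[C@@](C)(C(=O)O1)[C@H]2[C@@H]3C(=O)O | starting material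
2 | GA3 7-SEM ester | C=C1C[C@]23C[C@@]1(O)CC[C@H]2[C@@]12C=C[C@H](O)[C@@](C)(C(=O)O1)[C@H]2[C@@H]3C(=O)OCOCC[Si](C)(C)C | intermediate
3 | 3-O-TBS-GA3 7-SEM ester | C=C1C[C@]23C[C@@]1(O)CC[C@H]2[C@@]12C=C[C@H](O[Si](C)(C)C(C)(C)C)[C@@](C)(C(=O)O1)[C@H]2[C@@H]3C(=O)OCOCC[Si](C)(C)C | intermediate
4 | 16-norketone: 3-O-TBS-17-nor-16-oxo-GA3 7-SEM ester (13-hydroxy-16-ketone) | O=C1C[C@]23C[C@@]1(O)CC[C@H]2[C@@]12C=C[C@H](O[Si](C)(C)C(C)(C)C)[C@@](C)(C(=O)O1)[C@H]2[C@@H]3C(=O)OCOCC[Si](C)(C)C | intermediate (not isolated)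
5 | 3-O-TBS-17-nor-16-hydroxy-GA3 7-SEM ester (13,16-diol; C16 epimer mixture, centre left undefined because both epimers converge) | OC1C[C@]23C[C@@]1(O)CC[C@H]2[C@@]12C=C[C@H](O[Si](C)(C)C(C)(C)C)[C@@](C)(C(=O)O1)[C@H]2[C@@H]3C(=O)OCOCC[Si](C)(C)C | intermediate
6 | seco keto-aldehyde: 3-O-TBS-13,16-seco-17-nor-13-oxo-GA3-16-al 7-SEM ester (ring C is a cyclohexanone at C13; C8 carries CH2CHO on its β face) | O=CC[C@]23CC(=O)CC[C@H]2[C@@]12C=C[C@H](O[Si](C)(C)C(C)(C)C)[C@@](C)(C(=O)O1)[C@H]2[C@@H]3C(=O)OCOCC[Si](C)(C)C | intermediate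
7 | seco alkynyl ketone: as 6 but C8 carries a β-propargyl group (C15H2–C16≡C17H); 13-ketone | C#CC[C@]23CC(=O)CC[C@H]2[C@@]12C=C[C@H](O[Si](C)(C)C(C)(C)C)[C@@](C)(C(=O)O1)[C@H]2[C@@H]3C(=O)OCOCC[Si](C)(C)C | intermediate
8 | TMS enol ether: 13-trimethylsilyloxy C12=C13 enol ether of 7 | C#CC[C@]23CC(O[Si](C)(C)C)=CC[C@H]2[C@@]12C=C[C@H](O[Si](C)(C)C(C)(C)C)[C@@](C)(C(=O)O1)[C@H]2[C@@H]3C(=O)OCOCC[Si](C)(C)C | intermediate (not isolated)
9 | 12β-bromo ketone: (12R)-12-bromo derivative of 7, Br on the face of the C8 propargyl group | C#CC[C@]23CC(=O)[C@H](Br)C[C@H]2[C@@]12C=C[C@H](O[Si](C)(C)C(C)(C)C)[C@@](C)(C(=O)O1)[C@H]2[C@@H]3C(=O)OCOCC[Si](C)(C)C | intermediate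
10 | 12α-formate: (12S)-12-formyloxy derivative of 7 | C#CC[C@]23CC(=O)[C@@H](OC=O)C[C@H]2[C@@]12C=C[C@H](O[Si](C)(C)C(C)(C)C)[C@@](C)(C(=O)O1)[C@H]2[C@@H]3C(=O)OCOCC[Si](C)(C)C | intermediate (not isolated)
11 | 12α-hydroxy ketone: (12S)-12-hydroxy derivative of 7, OH on the face opposite the C8 propargyl group | C#CC[C@]23CC(=O)[C@@H](O)C[C@H]2[C@@]12C=C[C@H](O[Si](C)(C)C(C)(C)C)[C@@](C)(C(=O)O1)[C@H]2[C@@H]3C(=O)OCOCC[Si](C)(C)C | intermediate
12 | 3-O-TBS-GA87 7-SEM ester: (12S)-12α,13-dihydroxy, 12-OH cis to 13-OH and anti to the C15–C16 bridge | C=C1C[C@]23C[C@@]1(O)[C@@H](O)C[C@H]2[C@@]12C=C[C@H](O[Si](C)(C)C(C)(C)C)[C@@](C)(C(=O)O1)[C@H]2[C@@H]3C(=O)OCOCC[Si](C)(C)C | intermediate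
13 | GA87: (12S)-12α-hydroxy-GA3; 3β,12α,13-trihydroxy, C1=C2, 16-methylene, 19,10-lactone, 7-CO2H | C=C1C[C@]23C[C@@]1(O)[C@@H](O)C[C@H]2[C@@]12C=C[C@H](O)[C@@](C)(C(=O)O1)[C@H]2[C@@H]3C(=O)O | target

**Step count**
Total steps: 9. Longest linear sequence: 9 steps (fully linear from 1).

**Three steps most likely to fail**

Step 8. The ketyl must cyclise faster than it is simply reduced or loses its α-oxygen, and it must do so through the ring C chair with C15 and C10 axial, in which the 12α-oxygen is syn-axial to C10. The fallback replaces the radical closure by a polar, chromium-mediated one. It sets out from 11: Markovnikov hydroiodination of the terminal alkyne (B-iodo-9-BBN, then AcOH) gives the 2-iodoalkene F1. An intramolecular Nozaki–Hiyama–Kishi addition (CrCl2, NiCl2 cat., DMSO) of the vinylchromium to the chelating C13 ketone then closes ring D, and the route is rejoined at 12.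

Step 7. The SN2 displacement has to take place on the concave α face; dehydrobromination to the C11=C12 enone or a ketol transposition could intervene. The fallback sets the C12 centre late, by ketone reduction instead of substitution. It sets out from 7: Rubottom oxidation (enol ether 8, then dimethyldioxirane and mild acid work-up) puts oxygen on the β face and gives the 12β-hydroxy ketone F2. The same SmI2 ketyl–alkyne closure gives the 12-epi alcohol F3. Dess–Martin periodinane oxidises only the secondary alcohol, giving the 12-ketone F4. LiBH(s-Bu)3 at −78 °C is expected to deliver hydride from the β face, because the α face is shielded by the axial C10, and this returns the route to 12.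

Step 9. One acidic fluoride operation may be slow on the very hindered C7 SEM ester, or may harm the allylic lactone and the tertiary allylic diol. The fallback uses two orthogonal steps that avoid Brønsted acid. It sets out from 12: MgBr2·OEt2 (Et2O/MeNO2) cleaves the SEM ester by chelation and gives the 3-O-TBS-GA87 free acid F5. Buffered TASF (tris(dimethylamino)sulfonium difluorotrimethylsilicate) in DMF then removes the silyl ether and arrives at 13.

**Further compounds**
F1 | step 8 | 2-iodoalkene: 11 with the propargyl group converted to CH2–C(I)=CH2 | C=C(I)C[C@]23CC(=O)[C@@H](O)C[C@H]2[C@@]12C=C[C@H](O[Si](C)(C)C(C)(C)C)[C@@](C)(C(=O)O1)[C@H]2[C@@H]3C(=O)OCOCC[Si](C)(C)C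
F2 | step 7 | 12β-hydroxy ketone: (12R)-12-hydroxy epimer of 11 | C#CC[C@]23CC(=O)[C@H](O)C[C@H]2[C@@]12C=C[C@H](O[Si](C)(C)C(C)(C)C)[C@@](C)(C(=O)O1)[C@H]2[C@@H]3C(=O)OCOCC[Si](C)(C)C
F3 | step 7 | 12-epi alcohol: 12β-hydroxy epimer of 12 | C=C1C[C@]23C[C@@]1(O)[C@H](O)C[C@H]2[C@@]12C=C[C@H](O[Si](C)(C)C(C)(C)C)[C@@](C)(C(=O)O1)[C@H]2[C@@H]3C(=O)OCOCC[Si](C)(C)C
F4 | step 7 | 12-ketone: 3-O-TBS-12-oxo-GA3 7-SEM ester (13-hydroxy-12-ketone) | C=C1C[C@]23C[C@@]1(O)C(=O)C[C@H]2[C@@]12C=C[C@H](O[Si](C)(C)C(C)(C)C)[C@@](C)(C(=O)O1)[C@H]2[C@@H]3C(=O)OCOCC[Si](C)(C)C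
F5 | step 9 | 3-O-TBS-GA87 free acid | C=C1C[C@]23C[C@@]1(O)[C@@H](O)C[C@H]2[C@@]12C=C[C@H](O[Si](C)(C)C(C)(C)C)[C@@](C)(C(=O)O1)[C@H]2[C@@H]3C(=O)O
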